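**Retrosynthetic overview**

1. Numbering: O8 pyran oxygen, C9 hemiketal, C10 CHOH, C11 ketone, C12 carbinol, C13=C14–C15(=O) enone, C16 CMe2, C17 CHMe, C18 ring-fusion CH, C19 CH2; rings A (pyranone), B (pyran), C (seven-membered), D (cyclopentenone). Feature: the C12 hydroxyl lies 1,4 to C18 across the C13–C17 edge of ring C, so an oxygen bridge C12–O–C18 turns ring C into an 8-oxabicyclo[3.2.1]oct-3-en-2-one (C9 ketone, C10=C11) with ring D fused on C12–C13.
2. Key disconnection: intramolecular 3-oxidopyrylium–alkene (5+2) cycloaddition forming C12–C13 and C17–C18; the precursor is a 6-acyloxypyranone from Achmatowicz oxidation of a 2,5-disubstituted furan that carries the CMe2–ketal–(E)-crotyl tether.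
3. After the key step: C11 is oxygenated through the C10=C11 epoxide, then the C18–O bridge is cut by SmI2 and the resulting C9–C18 enolate is hydroxymethylated to bring in C19 regiospecifically.
4. Rings A and B arrive together by Michael addition of 4-hydroxy-5,6-dimethylpyran-2-one to the C18 methylene ketone and hemiketal closure on C9; ring D is then dehydrogenated, C11 oxidised and C10 hydroxylated last.
5. Ring order: furan → pyranone → rings C and D with the temporary bridge (key step) → ring B onto the purchased ring A.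

Key step: step 9

Assumption: C9 and C18 of the target, which can interconvert through the ring-opened enolisable C9 ketone, are taken to have the thermodynamically preferred arrangement (rings B and C trans-fused, anomeric hydroxyl axial, C19 anti to the C17 methyl); step 16 relies on this.

**Route**

Step 1
Reactants: 1 ethyl 2-(furan-2-yl)acetate; 2 iodomethane
Product: 4 ethyl 2-(furan-2-yl)-2-methylpropanoate, via monomethyl ester 3 (not isolated)
Conditions: NaH (2.5 equiv), MeI (3 equiv), THF/DMF, 0 °C → rt
Reagents that add atoms: iodomethane, CI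
Why: Exhaustive enolate C-methylation of an arylacetic ester should stop cleanly at the quaternary ester, which has no α-hydrogen left.

Step 2
Reactants: 4 ethyl 2-(furan-2-yl)-2-methylpropanoate; 5 acetonitrile
Product: 6 4-(furan-2-yl)-4-methyl-3-oxopentanenitrile
Conditions: MeCN (2.5 equiv), n-BuLi (2.4 equiv), THF, −78 °C; then 4, −78 °C → rt; dilute aq. HCl
Reagents that add atoms: acetonitrile, CC#N
Why: Claisen-type acylation of lithioacetonitrile by a non-enolisable ester is reliable even at a neopentyl carbonyl, the β-ketonitrile being held as its enolate until acidic work-up.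

Step 3
Reactants: 6 4-(furan-2-yl)-4-methyl-3-oxopentanenitrile
Product: 7 2-{2-[2-(furan-2-yl)propan-2-yl]-1,3-dioxolan-2-yl}acetonitrile
Conditions: TMSOCH2CH2OTMS (3 equiv), TMSOTf (0.1 equiv), CH2Cl2, −78 → −20 °C; pyridine quench
Reagents that add atoms: 1,2-bis(trimethylsilyloxy)ethane, C[Si](C)(C)OCCO[Si](C)(C)C
Why: Noyori ketalisation works at low temperature without protic acid, so the furan survives and the ketone is masked before any β,γ-unsaturation exists that could slip into conjugation.

Step 4
Reactants: 7 2-{2-[2-(furan-2-yl)propan-2-yl]-1,3-dioxolan-2-yl}acetonitrile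
Product: 9 2-{2-[2-(furan-2-yl)propan-2-yl]-1,3-dioxolan-2-yl}acetaldehyde, via aluminoimine 8 (not isolated)
Conditions: i-Bu2AlH (1.3 equiv), CH2Cl2, −78 °C; then aq. potassium sodium tartrate, pH 5 buffer
Reagents that add atoms: water, O
Why: Partial reduction of a nitrile with i-Bu2AlH stops at the N-aluminoimine, whose mild hydrolysis gives the aldehyde without over-reduction and without loss of the dioxolane.

Step 5
Reactants: 9 2-{2-[2-(furan-2-yl)propan-2-yl]-1,3-dioxolan-2-yl}acetaldehyde; 10 1,1-diiodoethane
Product: 11 2-[(E)-but-2-en-1-yl]-2-[2-(furan-2-yl)propan-2-yl]-1,3-dioxolane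
Conditions: CrCl2 (8 equiv), CH3CHI2 (2 equiv), THF, rt
Reagents that add atoms: 1,1-diiodoethane, CC(I)I
Why: Takai–Utimoto ethylidenation with the geminal dichromium reagent formed from CH3CHI2 and divalent chromium converts aldehydes into (E)-propenyl groups under non-basic conditions, fixing the alkene geometry that later controls C17.

Step 6
Reactants: 11 2-[(E)-but-2-en-1-yl]-2-[2-(furan-2-yl)propan-2-yl]-1,3-dioxolane; 12 formaldehyde (as paraformaldehyde)
Product: 14 {5-[2-(2-[(E)-but-2-en-1-yl]-1,3-dioxolan-2-yl)propan-2-yl]furan-2-yl}methanol, via 5-lithiofuran 13 (not isolated)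
Conditions: n-BuLi (1.1 equiv), THF, −78 → 0 °C; then (CH2O)n, 0 °C → rt
Reagents that add atoms: formaldehyde, C=O
Why: α-Lithiation of a 2-alkylfuran occurs only at the free C5 position, and the aryllithium adds to formaldehyde to give the furfuryl alcohol directly.

Step 7
Reactants: 14 {5-[2-(2-[(E)-but-2-en-1-yl]-1,3-dioxolan-2-yl)propan-2-yl]furan-2-yl}methanol
Product: 15 6-hydroxy-6-[2-(2-[(E)-but-2-en-1-yl]-1,3-dioxolan-2-yl)propan-2-yl]-2H-pyran-3(6H)-one (racemic at the acetal carbon)
Conditions: NBS (1.05 equiv), NaHCO3, NaOAc, THF/H2O (4:1), 0 °C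
Reagents that add atoms: water, O
Why: Achmatowicz oxidation is selective for the electron-rich furan over the isolated alkene and under bicarbonate buffer spares the dioxolane, while the new acetal centre forms racemic and is erased in step 9.

Step 8
Reactants: 15 6-hydroxy-6-[2-(2-[(E)-but-2-en-1-yl]-1,3-dioxolan-2-yl)propan-2-yl]-2H-pyran-3(6H)-one
Product: 16 6-[4-(methylthio)benzoyloxy]-6-[2-(2-[(E)-but-2-en-1-yl]-1,3-dioxolan-2-yl)propan-2-yl]-2H-pyran-3(6H)-one (racemic at the acetal carbon)
Conditions: 4-(MeS)C6H4COCl (1.5 equiv), Et3N, DMAP (0.2 equiv), CH2Cl2, 0 °C → rt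
Reagents that add atoms: 4-(methylthio)benzoyl chloride, CSc1ccc(cc1)C(Cl)=O
Why: DMAP-catalysed acylation of the tertiary hemiketal hydroxyl installs an aroate leaving group (chosen in place of acetate because it suits anion-binding catalysis), with the acetal carbon remaining racemic.

Step 9
Reactants: 16 6-[4-(methylthio)benzoyloxy]-6-[2-(2-[(E)-but-2-en-1-yl]-1,3-dioxolan-2-yl)propan-2-yl]-2H-pyran-3(6H)-one
Product: 18 bridged tricyclic enone (C9 ketone; C10=C11; C12–O–C18 bridge; C15 dioxolane; C14 syn and C17 methyl anti to the bridge), via oxidopyrylium ylide 17 (not isolated)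
Conditions: primary aminothiourea catalyst (trans-2-aminocyclohexyl aryl thiourea, 0.15 equiv), N,N'-bis[3,5-bis(trifluoromethyl)phenyl]thiourea (0.15 equiv), AcOH (0.15 equiv), toluene, 40 °C
Reagents that add atoms: none
Why: The primary amine condenses with the C9 ketone and the thiourea cocatalyst pulls the aroate from C12, giving the aminopyrylium equivalent of 3-oxidopyrylium 17, whose termini C12 and C18 add suprafacially across the tethered alkene (bonds C12–C13 and C17–C18) before hydrolysis returns the C9 ketone. The closest known reaction type is the amine–thiourea-catalysed intramolecular oxidopyrylium–alkene (5+2) cycloaddition of 6-acyloxypyranones derived from furfuryl alcohols. Ring D closes through the three-atom tether C16–C15–C14 by a 5-exo mode of addition of C12 to C13, and ring C appears as the carbocycle of the new 8-oxabicyclo[3.2.1]octenone by union of the five-atom unit C18–C9–C10–C11–C12 with C13=C17, the pyranone oxygen becoming the C12–O–C18 bridge. The bridge ties C12 and C18 to one face, the short tether allows only the exo orientation of C14 on C13 (syn to the bridge), and the E geometry then places the C17 methyl endo (anti to the bridge) by stereospecific suprafacial addition. The absolute sense comes from the catalyst alone, because the ylide is achiral and the racemic acetal centre of 16 is lost on ionisation; the catalyst antipode that gives 18 is selected in a trial run. The step needs intramolecular capture to outrun ylide dimerisation and needs the folded conformer, and both are promoted by the gem-dimethyl group and the dioxolane on the tether.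

Step 10
Reactants: 18 bridged tricyclic enone
Product: 19 bridged epoxy ketone (C10–C11 oxirane syn to the oxygen bridge)
Conditions: 30% aq. H2O2, NaOH, MeOH, 0 °C
Reagents that add atoms: hydrogen peroxide, OO
Why: Weitz–Scheffer epoxidation adds hydroperoxide to C11 from the exo face (syn to the bridge, away from the endo C17 methyl) and oxidises the only enone, the two new centres being transient because C10 is reduced in step 11 and C11 becomes a ketone in step 19.

Step 11
Reactants: 19 bridged epoxy ketone
Product: 20 bridged β-hydroxy ketone (C9 ketone; C10 methylene; C11 hydroxyl syn to the bridge)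
Conditions: SmI2 (2.1 equiv), THF/MeOH (4:1), −90 °C
Reagents that add atoms: none
Why: SmI2 reduction of an α,β-epoxy ketone opens the strained oxirane at the α C–O bond much faster than the ketyl can expel the bridging alkoxide, and methanol protonates the enolate at once, so two equivalents at low temperature should stop at the β-hydroxy ketone with C11 retained.

Step 12
Reactants: 20 bridged β-hydroxy ketone
Product: 21 C11 triethylsilyl ether of 20
Conditions: TESOTf, 2,6-lutidine, CH2Cl2, −78 °C
Reagents that add atoms: triethylsilyl triflate, CC[Si](CC)(CC)OS(=O)(=O)C(F)(F)F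
Why: Silylation with the silyl triflate and 2,6-lutidine at low temperature protects the β-hydroxyl without β-elimination, so that it cannot protonate the samarium enolate of step 13.

Step 13
Reactants: 21 C11 triethylsilyl ether; 12 formaldehyde (monomer in THF from paraformaldehyde)
Product: 23 bridge-opened hydroxymethyl ketone (C9 ketone; C18 CH–CH2OH as an epimer mixture; C12 tertiary hydroxyl; C11 OTES), via samarium enolate 22 (not isolated)
Conditions: SmI2 (2.5 equiv), THF, −78 °C; then CH2O (THF solution, 8 equiv), −78 → −40 °C; aq. NH4Cl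
Reagents that add atoms: formaldehyde, C=O
Why: SmI2 reductive cleavage of the α-alkoxy ketone (ketyl at C9, loss of the C18–O bond, second electron transfer) gives the trivalent samarium enolate only across C9–C18 and frees the C12 alkoxide, and a samarium-enolate aldol addition to formaldehyde then places C19 on C18 and not on C10, the C18 configuration being irrelevant because C18 becomes trigonal in step 14.

Step 14
Reactants: 23 bridge-opened hydroxymethyl ketone
Product: 25 α-methylene ketone (C18=C19 exocyclic enone; C12 hydroxyl free), via primary mesylate 24 (not isolated)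
Conditions: MsCl (1.2 equiv), Et3N (3 equiv), CH2Cl2, −20 → 0 °C
Reagents that add atoms: none
Why: Selective mesylation of the primary alcohol followed by E1cB elimination with Et3N is the standard route to an α-methylene ketone, the hindered tertiary C12 hydroxyl remaining untouched.

Step 15
Reactants: 25 α-methylene ketone
Product: 26 C12 tert-butyldimethylsilyl ether of 25
Conditions: TBSOTf (1.5 equiv), 2,6-lutidine, CH2Cl2, 0 °C → rt
Reagents that add atoms: tert-butyldimethylsilyl triflate, CC(C)(C)[Si](C)(C)OS(=O)(=O)C(F)(F)F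
Why: Silylation of the tertiary alcohol with the reactive silyl triflate removes the one nucleophile that could add to C19 (oxa-Michael) or later close a transannular ketal onto C9.

Step 16
Reactants: 26 C12 silyl ether of the α-methylene ketone; 27 4-hydroxy-5,6-dimethyl-2H-pyran-2-one
Product: 29 tetracyclic silyl ketal (rings A to D; C9 OTBS; C11 OTES; C12 OTBS; C15 dioxolane), via hemiketal 28 (not isolated)
Conditions: 27 (1.2 equiv), Et3N (0.3 equiv), MeCN, rt; then 2,6-lutidine, TBSOTf, CH2Cl2, 0 °C
Reagents that add atoms: 4-hydroxy-5,6-dimethyl-2H-pyran-2-one, Cc1oc(=O)cc(O)c1C; tert-butyldimethylsilyl triflate, CC(C)(C)[Si](C)(C)OS(=O)(=O)C(F)(F)F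
Why: Base-catalysed Michael addition of C3 of the 4-hydroxypyranone to the exocyclic enone (the addition used for warfarin-type adducts) is followed by hemiketal closure of the C4 hydroxyl onto C9, which forms ring B, and since enolate protonation and hemiketal formation are reversible C18 and C9 should settle with C19 anti to the C17 methyl, rings B and C trans-fused and the anomeric oxygen axial, an arrangement then fixed by silylation.

Step 17
Reactants: 29 tetracyclic silyl ketal
Product: 30 C15 ketone with free C11 hydroxyl (C9 OTBS and C12 OTBS kept)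
Conditions: 1 M aq. HCl, THF, 0 °C → rt
Reagents that add atoms: water, O
Why: Aqueous acid hydrolyses the strained dioxolane next to the quaternary C16 and the secondary triethylsilyl ether, whereas the tertiary and anomeric TBS ethers hydrolyse far more slowly.

Step 18
Reactants: 30 C15 ketone with free C11 hydroxyl
Product: 33 ring D enone (C13=C14–C15=O) with free C11 hydroxyl, via bis-silyl enol ether 31 (not isolated), via silylated enone 32 (not isolated)
Conditions: TMSOTf (2.5 equiv), Et3N (4 equiv), CH2Cl2, −78 → 0 °C; then Pd(OAc)2 (1.1 equiv), MeCN, rt; then citric acid, MeOH, rt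
Reagents that add atoms: none
Why: In this Ito–Saegusa oxidation C15 is the only enolisable carbonyl (C16 is quaternary, C9 is a ketal), so soft enolisation gives the C14=C15 silyl enol ether, palladium enolate formation and syn β-hydride elimination of H13 give the C13=C14 enone, and mild methanolysis then frees only the secondary C11 trimethylsilyl ether.

Step 19
Reactants: 33 ring D enone with free C11 hydroxyl
Product: 34 C11 ketone (C10 methylene; C9 OTBS; C12 OTBS)
Conditions: Dess–Martin periodinane, NaHCO3, CH2Cl2, rt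
Reagents that add atoms: none
Why: Dess–Martin oxidation of the only free hydroxyl gives the C11 ketone under buffered, non-enolising conditions.

Step 20
Reactants: 34 C11 ketone
Product: 38 CNP0525404.1 (target), via silyl enol ether 35 (not isolated), via silyloxy oxirane 36 (not isolated), via silyloxy ketone 37 (not isolated)
Conditions: TMSOTf (1.3 equiv), Et3N (2 equiv), CH2Cl2, −78 → −20 °C; then dimethyldioxirane (acetone solution, 1.2 equiv), −78 → −40 °C; then 48% aq. HF, MeCN, 0 °C → rt
Reagents that add atoms: dimethyldioxirane, CC1(C)OO1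
Why: In this Rubottom oxidation the C11 ketone can enolise only toward C10, dimethyldioxirane epoxidises the electron-rich silyl enol ether much faster than the enone or the pyranone and should approach anti to the axial C9 silyloxy and the C12 silyloxy groups, which places the C10 oxygen trans to both as in the target, and after silyl migration aqueous HF removes all three silyl groups.

**Compound list**

1 | ethyl 2-(furan-2-yl)acetate | CCOC(=O)Cc1ccco1 | starting material
2 | iodomethane | CI | starting material
3 | ethyl 2-(furan-2-yl)propanoate (racemic) | CCOC(=O)C(C)c1ccco1 | intermediate (not isolated)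
4 | ethyl 2-(furan-2-yl)-2-methylpropanoate | CCOC(=O)C(C)(C)c1ccco1 | intermediate
5 | acetonitrile | CC#N | starting material
6 | 4-(furan-2-yl)-4-methyl-3-oxopentanenitrile | N#CCC(=O)C(C)(C)c1ccco1 | intermediate
7 | 2-{2-[2-(furan-2-yl)propan-2-yl]-1,3-dioxolan-2-yl}acetonitrile | N#CCC1(OCCO1)C(C)(C)c1ccco1 | intermediate
8 | N-(diisobutylalumino)imine of aldehyde 9 | CC(C)C[Al](CC(C)C)N=CCC1(OCCO1)C(C)(C)c1ccco1 | intermediate (not isolated)
9 | 2-{2-[2-(furan-2-yl)propan-2-yl]-1,3-dioxolan-2-yl}acetaldehyde | O=CCC1(OCCO1)C(C)(C)c1ccco1 | intermediate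
10 | 1,1-diiodoethane | CC(I)I | starting material
11 | 2-[(E)-but-2-en-1-yl]-2-[2-(furan-2-yl)propan-2-yl]-1,3-dioxolane | C/C=C/CC1(OCCO1)C(C)(C)c1ccco1 | intermediate
12 | formaldehyde (used as paraformaldehyde) | C=O | starting material
13 | 5-lithio derivative of furan 11 | [Li]c1ccc(o1)C(C)(C)C1(C/C=C/C)OCCO1 | intermediate (not isolated)
14 | {5-[2-(2-[(E)-but-2-en-1-yl]-1,3-dioxolan-2-yl)propan-2-yl]furan-2-yl}methanol | OCc1ccc(o1)C(C)(C)C1(C/C=C/C)OCCO1 | intermediate
15 | 6-hydroxy-6-[2-(2-[(E)-but-2-en-1-yl]-1,3-dioxolan-2-yl)propan-2-yl]-2H-pyran-3(6H)-one (racemic) | OC1(C(C)(C)C2(C/C=C/C)OCCO2)OCC(=O)C=C1 | intermediate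
16 | 6-[4-(methylthio)benzoyloxy] analogue of 15 (racemic; key-step precursor) | CSc1ccc(cc1)C(=O)OC1(C(C)(C)C2(C/C=C/C)OCCO2)OCC(=O)C=C1 | intermediate
17 | 3-oxidopyrylium ylide carrying the tether at C12 (present as its catalyst-bound aminopyrylium equivalent) | [O-]c1c[o+]c(cc1)C(C)(C)C1(C/C=C/C)OCCO1 | intermediate (not isolated)
18 | bridged tricyclic enone: C9 ketone, C10=C11, C12–O–C18 bridge, C15 dioxolane, C14 syn and C17 methyl anti to the bridge | O=C1C=C[C@@]23O[C@@H]1[C@@H](C)[C@@H]2CC4(OCCO4)C3(C)C | intermediate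
19 | C10–C11 epoxide of 18, oxirane syn to the bridge | O=C1[C@H]5O[C@H]5[C@@]23O[C@@H]1[C@@H](C)[C@@H]2CC4(OCCO4)C3(C)C | intermediate
20 | bridged β-hydroxy ketone: C9 ketone, C11 hydroxyl syn to the bridge | O=C1C[C@@H](O)[C@@]23O[C@@H]1[C@@H](C)[C@@H]2CC4(OCCO4)C3(C)C | intermediate
21 | C11 triethylsilyl ether of 20 | O=C1C[C@@H](O[Si](CC)(CC)CC)[C@@]23O[C@@H]1[C@@H](C)[C@@H]2CC4(OCCO4)C3(C)C | intermediate
22 | trivalent samarium C9–C18 enolate and C12 alkoxide | I[Sm](I)OC1C[C@@H](O[Si](CC)(CC)CC)[C@@]2(O[Sm](I)I)[C@@H](CC3(OCCO3)C2(C)C)[C@H](C)C=1 | intermediate (not isolated)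
23 | bridge-opened hydroxymethyl ketone: C9 ketone, C18 CH–CH2OH (epimers), C12 hydroxyl, C11 OTES, ring D trans-fused | O=C1C[C@@H](O[Si](CC)(CC)CC)[C@@]2(O)[C@@H](CC3(OCCO3)C2(C)C)[C@H](C)C1CO | intermediate
24 | primary mesylate of 23 | O=C1C[C@@H](O[Si](CC)(CC)CC)[C@@]2(O)[C@@H](CC3(OCCO3)C2(C)C)[C@H](C)C1COS(C)(=O)=O | intermediate (not isolated)
25 | α-methylene ketone: C18=C19, C12 hydroxyl free | O=C1C[C@@H](O[Si](CC)(CC)CC)[C@@]2(O)[C@@H](CC3(OCCO3)C2(C)C)[C@H](C)C1=C | intermediate
26 | C12 tert-butyldimethylsilyl ether of 25 | O=C1C[C@@H](O[Si](CC)(CC)CC)[C@@]2(O[Si](C)(C)C(C)(C)C)[C@@H](CC3(OCCO3)C2(C)C)[C@H](C)C1=C | intermediate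
27 | 4-hydroxy-5,6-dimethyl-2H-pyran-2-one | Cc1oc(=O)cc(O)c1C | starting material
28 | tetracyclic hemiketal: rings A to D, C9 hydroxyl axial, rings B and C trans-fused, C11 OTES, C12 OTBS, C15 dioxolane | Cc1oc(=O)c2c(c1C)O[C@]1(O)C[C@@H](O[Si](CC)(CC)CC)[C@@]3(O[Si](C)(C)C(C)(C)C)[C@@H](CC4(OCCO4)C3(C)C)[C@H](C)[C@H]1C2 | intermediate (not isolated)
29 | C9 tert-butyldimethylsilyl ketal of 28 | Cc1oc(=O)c2c(c1C)O[C@]1(O[Si](C)(C)C(C)(C)C)C[C@@H](O[Si](CC)(CC)CC)[C@@]3(O[Si](C)(C)C(C)(C)C)[C@@H](CC4(OCCO4)C3(C)C)[C@H](C)[C@H]1C2 | intermediate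
30 | C15 ketone with free C11 hydroxyl, C9 and C12 OTBS | Cc1oc(=O)c2c(c1C)O[C@]1(O[Si](C)(C)C(C)(C)C)C[C@@H](O)[C@@]3(O[Si](C)(C)C(C)(C)C)[C@@H](CC(=O)C3(C)C)[C@H](C)[C@H]1C2 | intermediate
31 | C14=C15 trimethylsilyl enol ether with C11 OTMS | Cc1oc(=O)c2c(c1C)O[C@]1(O[Si](C)(C)C(C)(C)C)C[C@@H](O[Si](C)(C)C)[C@@]3(O[Si](C)(C)C(C)(C)C)[C@@H](C=C(O[Si](C)(C)C)C3(C)C)[C@H](C)[C@H]1C2 | intermediate (not isolated)
32 | ring D enone with C11 OTMS | Cc1oc(=O)c2c(c1C)O[C@]1(O[Si](C)(C)C(C)(C)C)C[C@@H](O[Si](C)(C)C)[C@@]3(O[Si](C)(C)C(C)(C)C)C(=CC(=O)C3(C)C)[C@H](C)[C@H]1C2 | intermediate (not isolated)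
33 | ring D enone with free C11 hydroxyl | Cc1oc(=O)c2c(c1C)O[C@]1(O[Si](C)(C)C(C)(C)C)C[C@@H](O)[C@@]3(O[Si](C)(C)C(C)(C)C)C(=CC(=O)C3(C)C)[C@H](C)[C@H]1C2 | intermediate
34 | C11 ketone, C10 methylene, C9 and C12 OTBS | Cc1oc(=O)c2c(c1C)O[C@]1(O[Si](C)(C)C(C)(C)C)CC(=O)[C@@]3(O[Si](C)(C)C(C)(C)C)C(=CC(=O)C3(C)C)[C@H](C)[C@H]1C2 | intermediate
35 | C10=C11 trimethylsilyl enol ether of 34 | Cc1oc(=O)c2c(c1C)O[C@]1(O[Si](C)(C)C(C)(C)C)C=C(O[Si](C)(C)C)[C@@]3(O[Si](C)(C)C(C)(C)C)C(=CC(=O)C3(C)C)[C@H](C)[C@H]1C2 | intermediate (not isolated)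
36 | C10–C11 silyloxy oxirane, oxygen anti to the C9 and C12 silyloxy groups | Cc1oc(=O)c2c(c1C)O[C@]1(O[Si](C)(C)C(C)(C)C)[C@@H]5O[C@]5(O[Si](C)(C)C)[C@@]3(O[Si](C)(C)C(C)(C)C)C(=CC(=O)C3(C)C)[C@H](C)[C@H]1C2 | intermediate (not isolated)
37 | C10 trimethylsilyloxy C11 ketone, C9 and C12 OTBS | Cc1oc(=O)c2c(c1C)O[C@]1(O[Si](C)(C)C(C)(C)C)[C@H](O[Si](C)(C)C)C(=O)[C@@]3(O[Si](C)(C)C(C)(C)C)C(=CC(=O)C3(C)C)[C@H](C)[C@H]1C2 | intermediate (not isolated)
38 | CNP0525404.1 | Cc1oc(=O)c2c(c1C)O[C@]1(O)[C@H](O)C(=O)[C@@]3(O)C(=CC(=O)C3(C)C)[C@H](C)[C@H]1C2 | target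

**Step count**

Total steps: 20. Longest linear sequence: 20 (from 1; pyranone 27 is purchased).

**Steps most likely to fail**

Step 9. Bond formation at C12 next to the quaternary C16 may be slow enough for the ylide to dimerise, or the catalyst may discriminate the two faces of the ylide poorly with a 1,2-disubstituted alkene. Fallback (from 16, back at 18): the cycloaddition is run without chiral control with N-methylpyrrolidine in MeCN at 60 °C to give the racemic cycloadduct F1. Luche reduction (NaBH4, CeCl3·7H2O, MeOH, −78 °C) gives the racemic allylic alcohol F2, which is esterified with (S)-O-methylmandelic acid (DCC, DMAP). The diastereomeric esters are separated by chromatography or crystallisation; the wanted mandelate ester F3 is kept and the diastereomeric mandelate ester F4 is set aside. Methanolysis of F3 (K2CO3, MeOH) gives the single-enantiomer allylic alcohol F5, and oxidation with MnO2 returns 18.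

Step 13. The samarium enolate may be protonated before it meets formaldehyde, or capture of monomeric formaldehyde may be slow, which would give the C18-unsubstituted ketone and lose the regiochemical information. Fallback (from 21, back at 23): the bridge is cut with lithium in liquid NH3/THF at −78 °C and, after removal of the ammonia, the lithium enolate and alkoxide are silylated with TMSCl/Et3N to give the isolable bis-silyl enol ether F6 (C9–C18 silyl enol ether, C12 trimethylsilyl ether). Lewis acid-catalysed hydroxymethylation of F6 with aqueous formaldehyde and Yb(OTf)3 (Mukaiyama-type aldol in water), followed by citric acid in MeOH to free the C12 hydroxyl, gives 23.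

Step 20. The C9 silyl ketal may ionise under the Lewis acidic enol silylation and open ring B toward a vinylogous ester, or the epoxidation may show poor face selectivity. Fallback (from 34, back at 38): the potassium enolate is formed with KN(SiMe3)2 in THF at −78 °C and oxidised with 2-(phenylsulfonyl)-3-phenyloxaziridine (Davis hydroxylation), whose bulk should reinforce approach anti to the two silyloxy groups, giving the C10 hydroxy bis-silyl ether F7. Aqueous HF in MeCN then gives 38.

**Further compounds**

F1 | step 9 | racemic cycloadduct (18 and its mirror image, 1:1) | O=C1C=C[C@@]23O[C@@H]1[C@@H](C)[C@@H]2CC4(OCCO4)C3(C)C.O=C1C=C[C@]23O[C@H]1[C@H](C)[C@H]2CC4(OCCO4)C3(C)C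
F2 | step 9 | racemic allylic alcohol (C9 carbinol, hydroxyl anti to the bridge) | O[C@@H]1C=C[C@@]23O[C@@H]1[C@@H](C)[C@@H]2CC4(OCCO4)C3(C)C.O[C@H]1C=C[C@]23O[C@H]1[C@H](C)[C@H]2CC4(OCCO4)C3(C)C
F3 | step 9 | (S)-O-methylmandelate of the wanted allylic alcohol enantiomer | CO[C@H](C(=O)O[C@@H]1C=C[C@@]23O[C@@H]1[C@@H](C)[C@@H]2CC4(OCCO4)C3(C)C)c1ccccc1
F4 | step 9 | (S)-O-methylmandelate of the mirror-image allylic alcohol | CO[C@H](C(=O)O[C@H]1C=C[C@]23O[C@H]1[C@H](C)[C@H]2CC4(OCCO4)C3(C)C)c1ccccc1
F5 | step 9 | single-enantiomer allylic alcohol | O[C@@H]1C=C[C@@]23O[C@@H]1[C@@H](C)[C@@H]2CC4(OCCO4)C3(C)C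
F6 | step 13 | C9–C18 trimethylsilyl enol ether with C12 OTMS and C11 OTES | C[Si](C)(C)OC1C[C@@H](O[Si](CC)(CC)CC)[C@@]2(O[Si](C)(C)C)[C@@H](CC3(OCCO3)C2(C)C)[C@H](C)C=1
F7 | step 20 | C10 hydroxy C11 ketone with C9 and C12 OTBS | Cc1oc(=O)c2c(c1C)O[C@]1(O[Si](C)(C)C(C)(C)C)[C@H](O)C(=O)[C@@]3(O[Si](C)(C)C(C)(C)C)C(=CC(=O)C3(C)C)[C@H](C)[C@H]1C2
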